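**Plan**

- Retrosynthesis: after global desilylation, the 42-membered lactone ring (C1–C41 plus the ring oxygen) is cut at C31–C32, then at the C1–O41 ester, at C3–C4 (Stille) and at C19–C20 (Ni/Cr), leaving three fragments: the C5–C19 polyol, C20–C31 and C32–C50.
- Enabling feature: C31 is an isolated ring carbinol flanked only by methylenes (C28–C30 towards C27, the C32–C37 hexamethylene run towards the C38=C39 Z-alkene). A C31 aldehyde and a C32 primary iodide, two electrophilic carbons, can therefore be joined last by reductive cobalt/chromium polarity reversal of C32, which closes the ring and sets C31 in one event.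
- Forward: two-directional Ir-catalysed allylation of propane-1,3-diol builds the C2-symmetric all-anti C9–C15 core (C11/C13, then C9/C15); mono-acylation desymmetrises it; C7 follows by allylation and C17/C18 by anti-crotylation.
- Stereochemistry: C27 from (S)-1,2-epoxyhex-5-ene and C49 from (R)-propylene oxide; C23 and C41 by catalyst-controlled allylation; C42/C43 by auxiliary-controlled syn-aldol; C19 by Felkin-controlled Ni/Cr addition; C31 by the chiral ligand on chromium. C4=C5 and C20=C21 come from Z-selective iodo-olefination, C38=C39 from Z-selective cross-metathesis, C2=C3 from the stannane.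
- Joining order: C20–C31 with C5–C19 at C19–C20, then C1–C4, esterification at O41 with C32–C50, ring closure at C31–C32, desilylation.

Key step: step 40

Remark: locants follow the target (C1 = lactone carbonyl, C41 = carbon bearing the ring oxygen, C50 = terminal methyl); "as in target" means the same spatial arrangement as at that carbon of the target, and the SMILES are definitive. TBS = tert-butyldimethylsilyl, PMB = 4-methoxybenzyl.
Assumption: the ligand antipodes quoted for the iridium-catalysed additions are those expected to attack the stated aldehyde face; the stated face defines each step.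
Assumption: (E)-3-(tributylstannyl)acrylic acid and (S)-4-benzyl-3-propanoyl-1,3-thiazolidine-2-thione are bought.

**Fragment C5–C19**

Step 1
Reactants: 1 propane-1,3-diol
Product: 2 (4S,6S)-nona-1,8-diene-4,6-diol
Conditions: allyl acetate, [Ir(cod)Cl]2 (5 mol%), (S)-Cl,MeO-BIPHEP (10 mol%), 4-chloro-3-nitrobenzoic acid (20 mol%), Cs2CO3 (40 mol%), 1,4-dioxane, 90 °C
Reagents that add atoms: allyl acetate CC(=O)OCC=C
Why: Two-directional Ir-catalysed transfer-hydrogenative allylation (Krische allylation), in which each CH2OH is dehydrogenated to the aldehyde and allylated on its Si face by the chiral π-allyliridium complex, so that C11 and C13 should arise together as the C2-symmetric anti diol under ligand control.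

Step 2
Reactants: 2 (4S,6S)-nona-1,8-diene-4,6-diol
Product: 3 (4S,6S)-4,6-bis(tert-butyldimethylsilyloxy)nona-1,8-diene
Conditions: TBSOTf, 2,6-lutidine, CH2Cl2, 0 °C
Reagents that add atoms: tert-butyldimethylsilyl trifluoromethanesulfonate CC(C)(C)[Si](C)(C)OS(=O)(=O)C(F)(F)F
Why: Standard silylation of both secondary hydroxyls with the silyl triflate, giving ethers that survive ozone, hydride and the basic iridium conditions.

Step 3
Reactants: 3 (4S,6S)-4,6-bis(tert-butyldimethylsilyloxy)nona-1,8-diene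
Product: 5 (3S,5S)-3,5-bis(tert-butyldimethylsilyloxy)heptane-1,7-diol, via bis-ozonide 4 (not isolated)
Conditions: O3, CH2Cl2, −78 °C; then NaBH4, MeOH, −78 °C to rt
Reagents that add atoms: ozone [O-][O+]=O
Why: Ozonolysis of both terminal alkenes followed by reductive work-up should give the chain-shortened diol (C9 and C15 as CH2OH) without touching the stereocentres.

Step 4
Reactants: 5 (3S,5S)-3,5-bis(tert-butyldimethylsilyloxy)heptane-1,7-diol
Product: 6 (4R,6S,8S,10R)-6,8-bis(tert-butyldimethylsilyloxy)trideca-1,12-diene-4,10-diol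
Conditions: allyl acetate, [Ir(cod)Cl]2 (5 mol%), (R)-Cl,MeO-BIPHEP (10 mol%), 4-chloro-3-nitrobenzoic acid (20 mol%), Cs2CO3 (40 mol%), 1,4-dioxane, 90 °C
Reagents that add atoms: allyl acetate CC(=O)OCC=C
Why: Second two-directional Krische allylation with the antipodal ligand, which directs Re-face addition at both transient aldehydes and so should set C9 and C15 anti to C11 and C13 under catalyst control.

Step 5
Reactants: 6 (4R,6S,8S,10R)-6,8-bis(tert-butyldimethylsilyloxy)trideca-1,12-diene-4,10-diol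
Product: 7 (4R,6S,8S,10R)-4,6,8,10-tetrakis(tert-butyldimethylsilyloxy)trideca-1,12-diene
Conditions: TBSOTf, 2,6-lutidine, CH2Cl2, 0 °C
Reagents that add atoms: tert-butyldimethylsilyl trifluoromethanesulfonate CC(C)(C)[Si](C)(C)OS(=O)(=O)C(F)(F)F
Why: Silylation of the two new secondary hydroxyls as in step 2.

Step 6
Reactants: 7 (4R,6S,8S,10R)-4,6,8,10-tetrakis(tert-butyldimethylsilyloxy)trideca-1,12-diene
Product: 9 (3R,5S,7S,9R)-3,5,7,9-tetrakis(tert-butyldimethylsilyloxy)undecane-1,11-diol, via bis-ozonide 8 (not isolated)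
Conditions: O3, CH2Cl2, −78 °C; then NaBH4, MeOH, −78 °C to rt
Reagents that add atoms: ozone [O-][O+]=O
Why: Ozonolysis with reductive work-up as in step 3, giving the C2-symmetric C7–C17 diol whose two ends are homotopic.

Step 7
Reactants: 9 (3R,5S,7S,9R)-3,5,7,9-tetrakis(tert-butyldimethylsilyloxy)undecane-1,11-diol
Product: 10 (3R,5S,7S,9R)-11-hydroxy-3,5,7,9-tetrakis(tert-butyldimethylsilyloxy)undecyl 2,2-dimethylpropanoate
Conditions: pivaloyl chloride (1 equiv), pyridine, CH2Cl2, −20 °C; unreacted 9 and the bis-pivalate are recycled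
Reagents that add atoms: pivaloyl chloride CC(C)(C)C(Cl)=O
Why: Statistical mono-acylation, which is acceptable because the two primary hydroxyls of the C2-symmetric diol are homotopic and either one gives the same mono-ester (O17 acylated, O7 free).

Step 8
Reactants: 10 (3R,5S,7S,9R)-11-hydroxy-3,5,7,9-tetrakis(tert-butyldimethylsilyloxy)undecyl 2,2-dimethylpropanoate
Product: 11 C5–C17 homoallylic alcohol (terminal C5=CH2; 7-OH as in target; 9,11,13,15-OTBS; 17-O-pivaloyl)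
Conditions: allyl acetate, [Ir(cod)Cl]2 (2.5 mol%), (S)-Cl,MeO-BIPHEP (5 mol%), 4-chloro-3-nitrobenzoic acid (10 mol%), Cs2CO3 (20 mol%), THF, 100 °C
Reagents that add atoms: allyl acetate CC(=O)OCC=C
Why: Krische allylation of the free C7 carbinol with Si-face addition under ligand control, which should set C7 anti to C9 while the pivalate and silyl ethers are inert.

Step 9
Reactants: 11 C5–C17 homoallylic alcohol
Product: 13 C5–C17 5,7-diol (5-OH primary, 7-OH secondary; 9,11,13,15-OTBS; 17-O-pivaloyl), via ozonide 12 (not isolated)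
Conditions: O3, CH2Cl2, −78 °C; then NaBH4, MeOH, −78 to 0 °C
Reagents that add atoms: ozone [O-][O+]=O
Why: Ozonolysis with reductive work-up converts the terminal alkene into the C5 primary alcohol, and the pivalate survives borohydride at low temperature.

Step 10
Reactants: 13 C5–C17 5,7-diol
Product: 14 C5–C17 5,7,9,11,13,15-hexakis-OTBS 17-pivalate
Conditions: TBSOTf, 2,6-lutidine, CH2Cl2, 0 °C
Reagents that add atoms: tert-butyldimethylsilyl trifluoromethanesulfonate CC(C)(C)[Si](C)(C)OS(=O)(=O)C(F)(F)F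
Why: Silylation of both hydroxyls, which leaves the C5 oxygen as the only primary silyl ether so that it can later be released selectively.

Step 11
Reactants: 14 C5–C17 hexakis-OTBS 17-pivalate
Product: 15 C5–C17 primary alcohol (17-OH; 5,7,9,11,13,15-hexakis-OTBS)
Conditions: DIBAL-H, CH2Cl2, −78 °C; Rochelle salt work-up
Reagents that add atoms: none
Why: Reductive cleavage of the pivalate by the aluminium hydride frees O17 under conditions that leave silyl ethers untouched.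

Step 12
Reactants: 15 C5–C17 primary alcohol
Product: 16 C5–C19 homoallylic alcohol (17-OH and 18-methyl anti, both as in target; terminal C19=CH2)
Conditions: but-3-en-2-yl acetate, [Ir(cod)Cl]2 (2.5 mol%), (S)-SEGPHOS (5 mol%), 4-cyano-3-nitrobenzoic acid (10 mol%), Cs2CO3 (20 mol%), THF, 90 °C
Reagents that add atoms: but-3-en-2-yl acetate CC(OC(C)=O)C=C
Why: Ir-catalysed transfer-hydrogenative anti-crotylation (Krische crotylation), in which the (E)-σ-crotyliridium adds through a chair transition state to the Si face of the transient C17 aldehyde, so that the 17,18-anti relationship and the absolute configuration should both be set by the catalyst.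

Step 13
Reactants: 16 C5–C19 homoallylic alcohol
Product: 17 C5–C19 alkene, 5,7,9,11,13,15,17-heptakis-OTBS
Conditions: TBSOTf, 2,6-lutidine, CH2Cl2, 0 °C
Reagents that add atoms: tert-butyldimethylsilyl trifluoromethanesulfonate CC(C)(C)[Si](C)(C)OS(=O)(=O)C(F)(F)F
Why: Silylation of the hindered C17 hydroxyl with the reactive silyl triflate.

Step 14
Reactants: 17 C5–C19 alkene
Product: 19 C5–C19 aldehyde (C19 CHO; 18-methyl; heptakis-OTBS), via ozonide 18 (not isolated)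
Conditions: O3, CH2Cl2, −78 °C; then PPh3, −78 °C to rt; used crude
Reagents that add atoms: ozone [O-][O+]=O
Why: Ozonolysis with neutral phosphine work-up should give the α-methyl aldehyde without epimerising C18.

**Fragment C20–C31**

Step 15
Reactants: 20 1-[(3-bromopropoxy)methyl]-4-methoxybenzene; 21 (S)-2-(but-3-en-1-yl)oxirane
Product: 23 (5R)-9-[(4-methoxybenzyl)oxy]non-1-en-5-ol, via Grignard reagent 22 (not isolated)
Conditions: Mg, THF, rt; then CuI (10 mol%), 21, −30 to 0 °C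
Reagents that add atoms: none
Why: Copper-catalysed opening of the terminal epoxide at its CH2 carbon by the alkyl Grignard reagent, which keeps the chiral-pool epoxide carbon intact as C27 and brings C29–C31 with the protected C31 oxygen.

Step 16
Reactants: 23 (5R)-9-[(4-methoxybenzyl)oxy]non-1-en-5-ol
Product: 24 (5R)-5-(tert-butyldimethylsilyloxy)-9-[(4-methoxybenzyl)oxy]non-1-ene
Conditions: TBSCl, imidazole, DMF, rt
Reagents that add atoms: tert-butyldimethylsilyl chloride CC(C)(C)[Si](C)(C)Cl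
Why: Standard silylation of the C27 hydroxyl.

Step 17
Reactants: 24 (5R)-5-(tert-butyldimethylsilyloxy)-9-[(4-methoxybenzyl)oxy]non-1-ene
Product: 26 (5S)-5-(tert-butyldimethylsilyloxy)-9-[(4-methoxybenzyl)oxy]nonan-1-ol, via alkylborane 25 (not isolated)
Conditions: 9-BBN, THF, 0 °C to rt; then NaOH, H2O2, 0 °C
Reagents that add atoms: hydrogen peroxide OO
Why: Anti-Markovnikov hydroboration–oxidation of the terminal alkene gives the C23 primary alcohol (the descriptor changes by priority only).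

Step 18
Reactants: 26 (5S)-5-(tert-butyldimethylsilyloxy)-9-[(4-methoxybenzyl)oxy]nonan-1-ol
Product: 27 C21–C31 homoallylic alcohol (terminal C21=CH2; 23-OH as in target; 27-OTBS; 31-OPMB)
Conditions: allyl acetate, [Ir(cod)Cl]2 (2.5 mol%), (S)-Cl,MeO-BIPHEP (5 mol%), 4-chloro-3-nitrobenzoic acid (10 mol%), Cs2CO3 (20 mol%), THF, 100 °C
Reagents that add atoms: allyl acetate CC(=O)OCC=C
Why: Krische allylation from the alcohol oxidation level with Si-face addition, so that C23 should be set by the catalyst independently of the remote C27 centre.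

Step 19
Reactants: 27 C21–C31 homoallylic alcohol
Product: 28 C21–C31 alkene, 23,27-bis-OTBS, 31-OPMB
Conditions: TBSOTf, 2,6-lutidine, CH2Cl2, 0 °C
Reagents that add atoms: tert-butyldimethylsilyl trifluoromethanesulfonate CC(C)(C)[Si](C)(C)OS(=O)(=O)C(F)(F)F
Why: Silylation of the C23 hydroxyl.

Step 20
Reactants: 28 C21–C31 alkene
Product: 30 C21–C31 aldehyde (C21 CHO), via ozonide 29 (not isolated)
Conditions: O3, CH2Cl2, −78 °C (Sudan Red 7B end point); then PPh3, −78 °C to rt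
Reagents that add atoms: ozone [O-][O+]=O
Why: Indicator-controlled ozonolysis cleaves the terminal alkene before the electron-rich PMB ring is attacked.

Step 21
Reactants: 30 C21–C31 aldehyde
Product: 31 C20–C31 (Z)-vinyl iodide (CH3–C20(I)=C21H, iodine cis to C22; 23,27-bis-OTBS; 31-OPMB)
Conditions: EtPPh3I, n-BuLi, THF, rt; I2, −78 °C; NaHMDS, −20 °C; then 30, −78 °C
Reagents that add atoms: ethyltriphenylphosphonium iodide CC[P+](c1ccccc1)(c1ccccc1)c1ccccc1.[I-]; iodine II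
Why: Zhao iodo-olefination, in which the non-stabilised α-iodo ylide should give the (Z)-2-iodoalk-2-ene under kinetic control, placing iodine cis to C22 as required for the C20=C21 geometry once C19 replaces iodine.

**Union and C1–C4**

Step 22
Reactants: 31 C20–C31 (Z)-vinyl iodide; 19 C5–C19 aldehyde
Product: 32 C5–C31 allylic alcohol (19-OH as in target; 5,7,9,11,13,15,17,23,27-nonakis-OTBS; 31-OPMB)
Conditions: 31 (1.5 equiv), CrCl2 (8 equiv), NiCl2 (1 mol%), DMSO, rt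
Reagents that add atoms: none
Why: Nozaki–Hiyama–Kishi coupling, in which the alkenylchromium formed with retention of the Z geometry adds to the aldehyde in the Felkin–Anh sense reinforced by the 1,3-anti preference of the C17 silyloxy group, so that 19-OH should emerge syn to the C18 methyl and anti to O17.

Step 23
Reactants: 32 C5–C31 allylic alcohol
Product: 33 C5–C31 decakis-OTBS ether (19-OTBS), 31-OPMB
Conditions: TBSOTf, 2,6-lutidine, CH2Cl2, −20 to 0 °C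
Reagents that add atoms: tert-butyldimethylsilyl trifluoromethanesulfonate CC(C)(C)[Si](C)(C)OS(=O)(=O)C(F)(F)F
Why: Silylation of the hindered allylic C19 hydroxyl with the silyl triflate under non-acidic conditions.

Step 24
Reactants: 33 C5–C31 decakis-OTBS ether
Product: 34 C5–C31 primary alcohol (5-OH; nine secondary OTBS; 31-OPMB)
Conditions: HF·pyridine, pyridine, THF, 0 °C
Reagents that add atoms: none
Why: Buffered fluoride cleaves the single primary silyl ether faster than the nine hindered secondary ones.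

Step 25
Reactants: 34 C5–C31 primary alcohol
Product: 35 C5–C31 aldehyde (C5 CHO)
Conditions: Dess–Martin periodinane, NaHCO3, CH2Cl2, rt
Reagents that add atoms: none
Why: Mild buffered oxidation to the β-silyloxy aldehyde without elimination or silyl loss.

Step 26
Reactants: 35 C5–C31 aldehyde
Product: 36 C4–C31 (Z)-vinyl iodide (CH3–C4(I)=C5H, iodine cis to C6)
Conditions: EtPPh3I, n-BuLi, THF, rt; I2, −78 °C; NaHMDS, −20 °C; then 35, −78 °C
Reagents that add atoms: ethyltriphenylphosphonium iodide CC[P+](c1ccccc1)(c1ccccc1)c1ccccc1.[I-]; iodine II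
Why: Second Zhao iodo-olefination, which should place iodine cis to C6 and so fix the 4Z geometry for the coming coupling.

Step 27
Reactants: 36 C4–C31 (Z)-vinyl iodide
Product: 37 C1–C31 (2E,4Z)-4-methyldienoic acid (nine secondary OTBS; 31-OPMB)
Conditions: (E)-Bu3SnCH=CHCO2H, Pd2(dba)3 (5 mol%), AsPh3 (40 mol%), i-Pr2NEt, NMP, 40 °C
Reagents that add atoms: (E)-3-(tributylstannyl)acrylic acid CCCC[Sn](CCCC)(CCCC)/C=C/C(O)=O
Why: Stille coupling, in which oxidative addition of zerovalent palladium into C4–I, transmetalation from tin and reductive elimination join C3 to C4 with retention at both alkenes and deliver the dienoic acid directly.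

**Fragment C32–C50**

Step 28
Reactants: 38 6-bromohex-1-ene; 39 (R)-2-methyloxirane
Product: 41 (R)-non-8-en-2-ol, via Grignard reagent 40 (not isolated)
Conditions: Mg, THF, rt; then CuI (10 mol%), 39, −30 to 0 °C
Reagents that add atoms: none
Why: Copper-catalysed opening of (R)-propylene oxide at its CH2 carbon keeps the chiral-pool centre intact as C49.

Step 29
Reactants: 41 (R)-non-8-en-2-ol
Product: 42 (R)-tert-butyldimethyl(non-8-en-2-yloxy)silane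
Conditions: TBSCl, imidazole, DMF, rt
Reagents that add atoms: tert-butyldimethylsilyl chloride CC(C)(C)[Si](C)(C)Cl
Why: Standard silylation of the C49 hydroxyl.

Step 30
Reactants: 42 (R)-tert-butyldimethyl(non-8-en-2-yloxy)silane
Product: 44 (R)-7-(tert-butyldimethylsilyloxy)octanal, via ozonide 43 (not isolated)
Conditions: O3, CH2Cl2, −78 °C; then PPh3, −78 °C to rt
Reagents that add atoms: ozone [O-][O+]=O
Why: Ozonolysis of the terminal alkene gives the C43 aldehyde.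

Step 31
Reactants: 44 (R)-7-(tert-butyldimethylsilyloxy)octanal; 45 (S)-4-benzyl-3-propanoyl-1,3-thiazolidine-2-thione
Product: 47 (S)-4-benzyl-3-[(2S,3R,9R)-9-(tert-butyldimethylsilyloxy)-3-hydroxy-2-methyldecanoyl]-1,3-thiazolidine-2-thione, via titanium enolate 46 (not isolated)
Conditions: 45, TiCl4 (1.05 equiv), i-Pr2NEt (1.1 equiv), NMP (1.1 equiv), CH2Cl2, 0 °C; then 44, 0 °C
Reagents that add atoms: none
Why: Titanium-mediated thiazolidinethione syn-aldol (Crimmins aldol), in which the (Z)-chlorotitanium enolate reacts through the non-chelated chair transition state with the benzyl group shielding one enolate face, so that the Evans-syn adduct should set C42 and C43.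

Step 32
Reactants: 47 aldol adduct
Product: 48 (S)-4-benzyl-3-[(2S,3R,9R)-3,9-bis(tert-butyldimethylsilyloxy)-2-methyldecanoyl]-1,3-thiazolidine-2-thione
Conditions: TBSOTf, 2,6-lutidine, CH2Cl2, 0 °C
Reagents that add atoms: tert-butyldimethylsilyl trifluoromethanesulfonate CC(C)(C)[Si](C)(C)OS(=O)(=O)C(F)(F)F
Why: Silylation of the C43 hydroxyl, which also blocks retro-aldol cleavage.

Step 33
Reactants: 48 silylated aldol adduct
Product: 49 (2R,3R,9R)-3,9-bis(tert-butyldimethylsilyloxy)-2-methyldecan-1-ol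
Conditions: NaBH4, THF/EtOH, 0 °C
Reagents that add atoms: none
Why: The activated N-acyl thiazolidinethione is reduced to the primary alcohol by borohydride with release of the auxiliary and without epimerising C42.

Step 34
Reactants: 49 (2R,3R,9R)-3,9-bis(tert-butyldimethylsilyloxy)-2-methyldecan-1-ol
Product: 50 (4S,5R,6R,12R)-6,12-bis(tert-butyldimethylsilyloxy)-5-methyltridec-1-en-4-ol
Conditions: allyl acetate, [Ir(cod)Cl]2 (2.5 mol%), (S)-Cl,MeO-BIPHEP (5 mol%), 4-chloro-3-nitrobenzoic acid (10 mol%), Cs2CO3 (20 mol%), THF, 100 °C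
Reagents that add atoms: allyl acetate CC(=O)OCC=C
Why: Krische allylation from the alcohol oxidation level, in which the transient α-methyl aldehyde is trapped on its Si face before it can epimerise, so that C41 should be set syn to the C42 methyl (Felkin sense, matched with the catalyst) to complete the syn,syn triad.

Step 35
Reactants: 51 8-bromooct-1-ene
Product: 52 8-iodooct-1-ene
Conditions: NaI, acetone, reflux
Reagents that add atoms: sodium iodide [Na+].[I-]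
Why: Finkelstein exchange driven by precipitation of sodium bromide.

Step 36
Reactants: 50 (4S,5R,6R,12R)-6,12-bis(tert-butyldimethylsilyloxy)-5-methyltridec-1-en-4-ol; 52 8-iodooct-1-ene
Product: 53 (7Z,10S,11R,12R,18R)-1-iodo-11-methyl-12,18-bis(tert-butyldimethylsilyloxy)nonadec-7-en-10-ol
Conditions: 52 (4 equiv), Grubbs Z-selective catalyst (cyclometalated N-adamantyl N-mesityl NHC ruthenium nitrate bearing a 2-isopropoxybenzylidene, 5 mol%), THF, 35 °C, static vacuum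
Reagents that add atoms: none
Why: Z-selective cross-metathesis, in which the cyclometalated ruthenium catalyst forms the side-bound all-syn metallacyclobutane and should give the C38=C39 Z-alkene, with excess 52 suppressing homodimerisation and the free hydroxyl and primary iodide tolerated.

**Endgame**

Step 37
Reactants: 37 C1–C31 dienoic acid; 53 C32–C50 iodo alcohol
Product: 55 seco ester (O41 acylated by C1; 31-OPMB; C32 iodide), via mixed anhydride 54 (not isolated)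
Conditions: 2,4,6-trichlorobenzoyl chloride, Et3N, THF, rt; then 53, DMAP, toluene, rt
Reagents that add atoms: none
Why: Yamaguchi esterification through the mixed anhydride and the acylpyridinium ion acylates the hindered C41 hydroxyl, the (2E) geometry being the stable one and the primary iodide inert at room temperature.

Step 38
Reactants: 55 seco ester
Product: 56 seco ester with free 31-OH
Conditions: DDQ, CH2Cl2/pH 7 buffer, 0 °C
Reagents that add atoms: none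
Why: Oxidative cleavage of the PMB ether by hydride abstraction at the electron-rich benzylic position leaves silyl ethers, the dienoate and the iodide untouched.

Step 39
Reactants: 56 seco ester with free 31-OH
Product: 57 seco ω-iodo aldehyde (C31 CHO, C32 CH2I)
Conditions: Dess–Martin periodinane, NaHCO3, CH2Cl2, rt
Reagents that add atoms: none
Why: Mild oxidation of the only free hydroxyl gives the cyclisation precursor.

Step 40
Reactants: 57 seco ω-iodo aldehyde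
Product: 58 42-membered macrolide (31R, free 31-OH; 7,9,11,13,15,17,19,23,27,43,49-undecakis-OTBS)
Conditions: CrCl2 (8 equiv), chiral sulfonamide–oxazoline ligand of the type used for asymmetric Nozaki–Hiyama–Kishi couplings (9 equiv, antipode giving Re-face addition), Et3N (9 equiv), cobalt phthalocyanine (C32H16CoN8, 20 mol%), LiCl, THF/MeCN, rt, syringe-pump addition of 57 to 1 mM
Reagents that add atoms: none
Why: Proposed new method: cobalt phthalocyanine, reduced by divalent chromium to monovalent cobalt, displaces iodide at C32, the alkylcobalt bond homolyses, and the C32 radical is captured by ligand-bound divalent chromium to give a C32–chromium species (trivalent) that adds to the C31 aldehyde bound to the same metal, so that two electrophilic carbons are joined by reductive polarity reversal of C32. The closest known reaction types are the intermolecular cobalt-catalysed alkylchromium addition of primary iodides to aldehydes and the ligand-controlled Nozaki–Hiyama–Kishi macrocyclisation of alkenyl iodides. The 42-membered lactone ring (C1–C41 plus the ring oxygen) closes in a 42-exo-trig addition to the carbonyl, favoured by slow addition at high dilution. The new stereocentre C31 is set by the chiral ligand on chromium through Re-face delivery, since the nearest stereocentres (C27 and C41) are four and ten bonds away and exert no bias. The step needs selectivity for the aldehyde over the dienoate ester, and capture of the C32 radical by chromium before it cyclises onto C38=C39 (a slow 7-exo mode) or adds to the dienoate; the aldehyde-selective organochromium, the unhindered primary iodide, the non-basic medium and the excess of divalent chromium should secure this.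

Step 41
Reactants: 58 macrolide undecakis-OTBS ether
Product: 59 CNP0392687.1
Conditions: HF·pyridine, pyridine, THF, 0 °C to rt
Reagents that add atoms: none
Why: Global fluoride-mediated desilylation under buffered conditions should release all eleven hydroxyls without lactone migration or isomerisation of the dienoate.

**Compound list**

1 | propane-1,3-diol | OCCCO | starting material
2 | (4S,6S)-nona-1,8-diene-4,6-diol | C=CC[C@H](O)C[C@@H](O)CC=C | intermediate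
3 | (4S,6S)-4,6-bis(tert-butyldimethylsilyloxy)nona-1,8-diene | C=CC[C@H](O[Si](C)(C)C(C)(C)C)C[C@@H](O[Si](C)(C)C(C)(C)C)CC=C | intermediate
4 | bis-ozonide (bis-1,2,4-trioxolane) of 3 | C1OC(OO1)C[C@H](O[Si](C)(C)C(C)(C)C)C[C@@H](O[Si](C)(C)C(C)(C)C)CC1OCOO1 | intermediate
5 | (3S,5S)-3,5-bis(tert-butyldimethylsilyloxy)heptane-1,7-diol | OCC[C@H](O[Si](C)(C)C(C)(C)C)C[C@@H](O[Si](C)(C)C(C)(C)C)CCO | intermediate
6 | (4R,6S,8S,10R)-6,8-bis(tert-butyldimethylsilyloxy)trideca-1,12-diene-4,10-diol | C=CC[C@@H](O)C[C@H](O[Si](C)(C)C(C)(C)C)C[C@@H](O[Si](C)(C)C(C)(C)C)C[C@H](O)CC=C | intermediate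
7 | (4R,6S,8S,10R)-4,6,8,10-tetrakis(tert-butyldimethylsilyloxy)trideca-1,12-diene | C=CC[C@@H](O[Si](C)(C)C(C)(C)C)C[C@H](O[Si](C)(C)C(C)(C)C)C[C@@H](O[Si](C)(C)C(C)(C)C)C[C@H](O[Si](C)(C)C(C)(C)C)CC=C | intermediate
8 | bis-ozonide of 7 | C1OC(OO1)C[C@@H](O[Si](C)(C)C(C)(C)C)C[C@H](O[Si](C)(C)C(C)(C)C)C[C@@H](O[Si](C)(C)C(C)(C)C)C[C@H](O[Si](C)(C)C(C)(C)C)CC1OCOO1 | intermediate
9 | (3R,5S,7S,9R)-3,5,7,9-tetrakis(tert-butyldimethylsilyloxy)undecane-1,11-diol (C7–C17) | OCC[C@@H](O[Si](C)(C)C(C)(C)C)C[C@H](O[Si](C)(C)C(C)(C)C)C[C@@H](O[Si](C)(C)C(C)(C)C)C[C@H](O[Si](C)(C)C(C)(C)C)CCO | intermediate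
10 | (3R,5S,7S,9R)-11-hydroxy-3,5,7,9-tetrakis(tert-butyldimethylsilyloxy)undecyl 2,2-dimethylpropanoate | OCC[C@@H](O[Si](C)(C)C(C)(C)C)C[C@H](O[Si](C)(C)C(C)(C)C)C[C@@H](O[Si](C)(C)C(C)(C)C)C[C@H](O[Si](C)(C)C(C)(C)C)CCOC(=O)C(C)(C)C | intermediate
11 | C5–C17 homoallylic alcohol (C5=CH2; 7-OH; 9,11,13,15-OTBS; 17-O-pivaloyl) | C=CC[C@H](O)C[C@@H](O[Si](C)(C)C(C)(C)C)C[C@H](O[Si](C)(C)C(C)(C)C)C[C@@H](O[Si](C)(C)C(C)(C)C)C[C@H](O[Si](C)(C)C(C)(C)C)CCOC(=O)C(C)(C)C | intermediate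
12 | ozonide of 11 | C1OC(OO1)C[C@H](O)C[C@@H](O[Si](C)(C)C(C)(C)C)C[C@H](O[Si](C)(C)C(C)(C)C)C[C@@H](O[Si](C)(C)C(C)(C)C)C[C@H](O[Si](C)(C)C(C)(C)C)CCOC(=O)C(C)(C)C | intermediate
13 | C5–C17 5,7-diol (9,11,13,15-OTBS; 17-O-pivaloyl) | OCC[C@H](O)C[C@@H](O[Si](C)(C)C(C)(C)C)C[C@H](O[Si](C)(C)C(C)(C)C)C[C@@H](O[Si](C)(C)C(C)(C)C)C[C@H](O[Si](C)(C)C(C)(C)C)CCOC(=O)C(C)(C)C | intermediate
14 | C5–C17 5,7,9,11,13,15-hexakis-OTBS 17-pivalate | CC(C)(C)[Si](C)(C)OCC[C@H](O[Si](C)(C)C(C)(C)C)C[C@@H](O[Si](C)(C)C(C)(C)C)C[C@H](O[Si](C)(C)C(C)(C)C)C[C@@H](O[Si](C)(C)C(C)(C)C)C[C@H](O[Si](C)(C)C(C)(C)C)CCOC(=O)C(C)(C)C | intermediate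
15 | C5–C17 primary alcohol (17-OH; hexakis-OTBS) | CC(C)(C)[Si](C)(C)OCC[C@H](O[Si](C)(C)C(C)(C)C)C[C@@H](O[Si](C)(C)C(C)(C)C)C[C@H](O[Si](C)(C)C(C)(C)C)C[C@@H](O[Si](C)(C)C(C)(C)C)C[C@H](O[Si](C)(C)C(C)(C)C)CCO | intermediate
16 | C5–C19 homoallylic alcohol (17-OH, 18-methyl anti; C19=CH2) | CC(C)(C)[Si](C)(C)OCC[C@H](O[Si](C)(C)C(C)(C)C)C[C@@H](O[Si](C)(C)C(C)(C)C)C[C@H](O[Si](C)(C)C(C)(C)C)C[C@@H](O[Si](C)(C)C(C)(C)C)C[C@H](O[Si](C)(C)C(C)(C)C)C[C@@H](O)[C@@H](C)C=C | intermediate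
17 | C5–C19 alkene, heptakis-OTBS | CC(C)(C)[Si](C)(C)OCC[C@H](O[Si](C)(C)C(C)(C)C)C[C@@H](O[Si](C)(C)C(C)(C)C)C[C@H](O[Si](C)(C)C(C)(C)C)C[C@@H](O[Si](C)(C)C(C)(C)C)C[C@H](O[Si](C)(C)C(C)(C)C)C[C@@H](O[Si](C)(C)C(C)(C)C)[C@@H](C)C=C | intermediate
18 | ozonide of 17 | CC(C)(C)[Si](C)(C)OCC[C@H](O[Si](C)(C)C(C)(C)C)C[C@@H](O[Si](C)(C)C(C)(C)C)C[C@H](O[Si](C)(C)C(C)(C)C)C[C@@H](O[Si](C)(C)C(C)(C)C)C[C@H](O[Si](C)(C)C(C)(C)C)C[C@@H](O[Si](C)(C)C(C)(C)C)[C@@H](C)C1OCOO1 | intermediate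
19 | C5–C19 aldehyde (C19 CHO; heptakis-OTBS) | CC(C)(C)[Si](C)(C)OCC[C@H](O[Si](C)(C)C(C)(C)C)C[C@@H](O[Si](C)(C)C(C)(C)C)C[C@H](O[Si](C)(C)C(C)(C)C)C[C@@H](O[Si](C)(C)C(C)(C)C)C[C@H](O[Si](C)(C)C(C)(C)C)C[C@@H](O[Si](C)(C)C(C)(C)C)[C@@H](C)C=O | intermediate
20 | 1-[(3-bromopropoxy)methyl]-4-methoxybenzene | COc1ccc(COCCCBr)cc1 | starting material
21 | (S)-2-(but-3-en-1-yl)oxirane | C=CCC[C@H]1CO1 | starting material
22 | {3-[(4-methoxybenzyl)oxy]propyl}magnesium bromide | COc1ccc(COCCC[Mg]Br)cc1 | intermediate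
23 | (5R)-9-[(4-methoxybenzyl)oxy]non-1-en-5-ol | C=CCC[C@H](O)CCCCOCc1ccc(OC)cc1 | intermediate
24 | (5R)-5-(tert-butyldimethylsilyloxy)-9-[(4-methoxybenzyl)oxy]non-1-ene | C=CCC[C@H](O[Si](C)(C)C(C)(C)C)CCCCOCc1ccc(OC)cc1 | intermediate
25 | B-alkyl-9-borabicyclo[3.3.1]nonane from 24 | C1CC2CCCC(C1)B2CCCC[C@H](O[Si](C)(C)C(C)(C)C)CCCCOCc1ccc(OC)cc1 | intermediate
26 | (5S)-5-(tert-butyldimethylsilyloxy)-9-[(4-methoxybenzyl)oxy]nonan-1-ol (C23–C31) | OCCCC[C@H](O[Si](C)(C)C(C)(C)C)CCCCOCc1ccc(OC)cc1 | intermediate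
27 | C21–C31 homoallylic alcohol (C21=CH2; 23-OH; 27-OTBS; 31-OPMB) | C=CC[C@H](O)CCC[C@H](O[Si](C)(C)C(C)(C)C)CCCCOCc1ccc(OC)cc1 | intermediate
28 | C21–C31 alkene, 23,27-bis-OTBS, 31-OPMB | C=CC[C@H](O[Si](C)(C)C(C)(C)C)CCC[C@H](O[Si](C)(C)C(C)(C)C)CCCCOCc1ccc(OC)cc1 | intermediate
29 | ozonide of 28 | C1OC(OO1)C[C@H](O[Si](C)(C)C(C)(C)C)CCC[C@H](O[Si](C)(C)C(C)(C)C)CCCCOCc1ccc(OC)cc1 | intermediate
30 | C21–C31 aldehyde | O=CC[C@H](O[Si](C)(C)C(C)(C)C)CCC[C@H](O[Si](C)(C)C(C)(C)C)CCCCOCc1ccc(OC)cc1 | intermediate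
31 | C20–C31 (Z)-vinyl iodide | C/C(I)=C/C[C@H](O[Si](C)(C)C(C)(C)C)CCC[C@H](O[Si](C)(C)C(C)(C)C)CCCCOCc1ccc(OC)cc1 | intermediate
32 | C5–C31 allylic alcohol (19-OH; nonakis-OTBS; 31-OPMB) | CC(C)(C)[Si](C)(C)OCC[C@H](O[Si](C)(C)C(C)(C)C)C[C@@H](O[Si](C)(C)C(C)(C)C)C[C@H](O[Si](C)(C)C(C)(C)C)C[C@@H](O[Si](C)(C)C(C)(C)C)C[C@H](O[Si](C)(C)C(C)(C)C)C[C@@H](O[Si](C)(C)C(C)(C)C)[C@@H](C)[C@H](O)/C(C)=C\C[C@H](O[Si](C)(C)C(C)(C)C)CCC[C@H](O[Si](C)(C)C(C)(C)C)CCCCOCc1ccc(OC)cc1 | intermediate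
33 | C5–C31 decakis-OTBS ether, 31-OPMB | CC(C)(C)[Si](C)(C)OCC[C@H](O[Si](C)(C)C(C)(C)C)C[C@@H](O[Si](C)(C)C(C)(C)C)C[C@H](O[Si](C)(C)C(C)(C)C)C[C@@H](O[Si](C)(C)C(C)(C)C)C[C@H](O[Si](C)(C)C(C)(C)C)C[C@@H](O[Si](C)(C)C(C)(C)C)[C@@H](C)[C@H](O[Si](C)(C)C(C)(C)C)/C(C)=C\C[C@H](O[Si](C)(C)C(C)(C)C)CCC[C@H](O[Si](C)(C)C(C)(C)C)CCCCOCc1ccc(OC)cc1 | intermediate
34 | C5–C31 primary alcohol (5-OH) | OCC[C@H](O[Si](C)(C)C(C)(C)C)C[C@@H](O[Si](C)(C)C(C)(C)C)C[C@H](O[Si](C)(C)C(C)(C)C)C[C@@H](O[Si](C)(C)C(C)(C)C)C[C@H](O[Si](C)(C)C(C)(C)C)C[C@@H](O[Si](C)(C)C(C)(C)C)[C@@H](C)[C@H](O[Si](C)(C)C(C)(C)C)/C(C)=C\C[C@H](O[Si](C)(C)C(C)(C)C)CCC[C@H](O[Si](C)(C)C(C)(C)C)CCCCOCc1ccc(OC)cc1 | intermediate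
35 | C5–C31 aldehyde (C5 CHO) | O=CC[C@H](O[Si](C)(C)C(C)(C)C)C[C@@H](O[Si](C)(C)C(C)(C)C)C[C@H](O[Si](C)(C)C(C)(C)C)C[C@@H](O[Si](C)(C)C(C)(C)C)C[C@H](O[Si](C)(C)C(C)(C)C)C[C@@H](O[Si](C)(C)C(C)(C)C)[C@@H](C)[C@H](O[Si](C)(C)C(C)(C)C)/C(C)=C\C[C@H](O[Si](C)(C)C(C)(C)C)CCC[C@H](O[Si](C)(C)C(C)(C)C)CCCCOCc1ccc(OC)cc1 | intermediate
36 | C4–C31 (Z)-vinyl iodide | C/C(I)=C/C[C@H](O[Si](C)(C)C(C)(C)C)C[C@@H](O[Si](C)(C)C(C)(C)C)C[C@H](O[Si](C)(C)C(C)(C)C)C[C@@H](O[Si](C)(C)C(C)(C)C)C[C@H](O[Si](C)(C)C(C)(C)C)C[C@@H](O[Si](C)(C)C(C)(C)C)[C@@H](C)[C@H](O[Si](C)(C)C(C)(C)C)/C(C)=C\C[C@H](O[Si](C)(C)C(C)(C)C)CCC[C@H](O[Si](C)(C)C(C)(C)C)CCCCOCc1ccc(OC)cc1 | intermediate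
37 | C1–C31 (2E,4Z)-4-methyldienoic acid | OC(=O)/C=C/C(C)=C\C[C@H](O[Si](C)(C)C(C)(C)C)C[C@@H](O[Si](C)(C)C(C)(C)C)C[C@H](O[Si](C)(C)C(C)(C)C)C[C@@H](O[Si](C)(C)C(C)(C)C)C[C@H](O[Si](C)(C)C(C)(C)C)C[C@@H](O[Si](C)(C)C(C)(C)C)[C@@H](C)[C@H](O[Si](C)(C)C(C)(C)C)/C(C)=C\C[C@H](O[Si](C)(C)C(C)(C)C)CCC[C@H](O[Si](C)(C)C(C)(C)C)CCCCOCc1ccc(OC)cc1 | intermediate
38 | 6-bromohex-1-ene | C=CCCCCBr | starting material
39 | (R)-2-methyloxirane | C[C@@H]1CO1 | starting material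
40 | hex-5-en-1-ylmagnesium bromide | C=CCCCC[Mg]Br | intermediate
41 | (R)-non-8-en-2-ol | C=CCCCCC[C@@H](C)O | intermediate
42 | (R)-tert-butyldimethyl(non-8-en-2-yloxy)silane | C=CCCCCC[C@@H](C)O[Si](C)(C)C(C)(C)C | intermediate
43 | ozonide of 42 | C1OC(OO1)CCCCC[C@@H](C)O[Si](C)(C)C(C)(C)C | intermediate
44 | (R)-7-(tert-butyldimethylsilyloxy)octanal | O=CCCCCC[C@@H](C)O[Si](C)(C)C(C)(C)C | intermediate
45 | (S)-4-benzyl-3-propanoyl-1,3-thiazolidine-2-thione | CCC(=O)N1[C@@H](Cc2ccccc2)CSC1=S | starting material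
46 | (Z)-trichlorotitanium enolate of 45 | C/C=C(\O[Ti](Cl)(Cl)Cl)N1[C@@H](Cc2ccccc2)CSC1=S | intermediate
47 | (S)-4-benzyl-3-[(2S,3R,9R)-9-(tert-butyldimethylsilyloxy)-3-hydroxy-2-methyldecanoyl]-1,3-thiazolidine-2-thione | S=C1SC[C@H](Cc2ccccc2)N1C(=O)[C@@H](C)[C@H](O)CCCCC[C@@H](C)O[Si](C)(C)C(C)(C)C | intermediate
48 | (S)-4-benzyl-3-[(2S,3R,9R)-3,9-bis(tert-butyldimethylsilyloxy)-2-methyldecanoyl]-1,3-thiazolidine-2-thione | S=C1SC[C@H](Cc2ccccc2)N1C(=O)[C@@H](C)[C@H](O[Si](C)(C)C(C)(C)C)CCCCC[C@@H](C)O[Si](C)(C)C(C)(C)C | intermediate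
49 | (2R,3R,9R)-3,9-bis(tert-butyldimethylsilyloxy)-2-methyldecan-1-ol | OC[C@@H](C)[C@H](O[Si](C)(C)C(C)(C)C)CCCCC[C@@H](C)O[Si](C)(C)C(C)(C)C | intermediate
50 | (4S,5R,6R,12R)-6,12-bis(tert-butyldimethylsilyloxy)-5-methyltridec-1-en-4-ol | C=CC[C@H](O)[C@@H](C)[C@H](O[Si](C)(C)C(C)(C)C)CCCCC[C@@H](C)O[Si](C)(C)C(C)(C)C | intermediate
51 | 8-bromooct-1-ene | C=CCCCCCCBr | starting material
52 | 8-iodooct-1-ene | C=CCCCCCCI | intermediate
53 | (7Z,10S,11R,12R,18R)-1-iodo-11-methyl-12,18-bis(tert-butyldimethylsilyloxy)nonadec-7-en-10-ol (C32–C50) | ICCCCCC/C=C\C[C@H](O)[C@@H](C)[C@H](O[Si](C)(C)C(C)(C)C)CCCCC[C@@H](C)O[Si](C)(C)C(C)(C)C | intermediate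
54 | mixed 2,4,6-trichlorobenzoic anhydride of 37 | O=C(OC(=O)c1c(Cl)cc(Cl)cc1Cl)/C=C/C(C)=C\C[C@H](O[Si](C)(C)C(C)(C)C)C[C@@H](O[Si](C)(C)C(C)(C)C)C[C@H](O[Si](C)(C)C(C)(C)C)C[C@@H](O[Si](C)(C)C(C)(C)C)C[C@H](O[Si](C)(C)C(C)(C)C)C[C@@H](O[Si](C)(C)C(C)(C)C)[C@@H](C)[C@H](O[Si](C)(C)C(C)(C)C)/C(C)=C\C[C@H](O[Si](C)(C)C(C)(C)C)CCC[C@H](O[Si](C)(C)C(C)(C)C)CCCCOCc1ccc(OC)cc1 | intermediate
55 | seco ester (31-OPMB, C32 iodide) | ICCCCCC/C=C\C[C@H](OC(=O)/C=C/C(C)=C\C[C@H](O[Si](C)(C)C(C)(C)C)C[C@@H](O[Si](C)(C)C(C)(C)C)C[C@H](O[Si](C)(C)C(C)(C)C)C[C@@H](O[Si](C)(C)C(C)(C)C)C[C@H](O[Si](C)(C)C(C)(C)C)C[C@@H](O[Si](C)(C)C(C)(C)C)[C@@H](C)[C@H](O[Si](C)(C)C(C)(C)C)/C(C)=C\C[C@H](O[Si](C)(C)C(C)(C)C)CCC[C@H](O[Si](C)(C)C(C)(C)C)CCCCOCc1ccc(OC)cc1)[C@@H](C)[C@H](O[Si](C)(C)C(C)(C)C)CCCCC[C@@H](C)O[Si](C)(C)C(C)(C)C | intermediate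
56 | seco ester with free 31-OH | ICCCCCC/C=C\C[C@H](OC(=O)/C=C/C(C)=C\C[C@H](O[Si](C)(C)C(C)(C)C)C[C@@H](O[Si](C)(C)C(C)(C)C)C[C@H](O[Si](C)(C)C(C)(C)C)C[C@@H](O[Si](C)(C)C(C)(C)C)C[C@H](O[Si](C)(C)C(C)(C)C)C[C@@H](O[Si](C)(C)C(C)(C)C)[C@@H](C)[C@H](O[Si](C)(C)C(C)(C)C)/C(C)=C\C[C@H](O[Si](C)(C)C(C)(C)C)CCC[C@H](O[Si](C)(C)C(C)(C)C)CCCCO)[C@@H](C)[C@H](O[Si](C)(C)C(C)(C)C)CCCCC[C@@H](C)O[Si](C)(C)C(C)(C)C | intermediate
57 | seco ω-iodo aldehyde (C31 CHO, C32 CH2I) | ICCCCCC/C=C\C[C@H](OC(=O)/C=C/C(C)=C\C[C@H](O[Si](C)(C)C(C)(C)C)C[C@@H](O[Si](C)(C)C(C)(C)C)C[C@H](O[Si](C)(C)C(C)(C)C)C[C@@H](O[Si](C)(C)C(C)(C)C)C[C@H](O[Si](C)(C)C(C)(C)C)C[C@@H](O[Si](C)(C)C(C)(C)C)[C@@H](C)[C@H](O[Si](C)(C)C(C)(C)C)/C(C)=C\C[C@H](O[Si](C)(C)C(C)(C)C)CCC[C@H](O[Si](C)(C)C(C)(C)C)CCCC=O)[C@@H](C)[C@H](O[Si](C)(C)C(C)(C)C)CCCCC[C@@H](C)O[Si](C)(C)C(C)(C)C | intermediate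
58 | 42-membered macrolide, undecakis-OTBS, free 31-OH (31R) | CC1=C/C[C@H](O[Si](C)(C)C(C)(C)C)C[C@@H](O[Si](C)(C)C(C)(C)C)C[C@H](O[Si](C)(C)C(C)(C)C)C[C@@H](O[Si](C)(C)C(C)(C)C)C[C@H](O[Si](C)(C)C(C)(C)C)C[C@@H](O[Si](C)(C)C(C)(C)C)[C@@H](C)[C@H](O[Si](C)(C)C(C)(C)C)/C(C)=C\C[C@H](O[Si](C)(C)C(C)(C)C)CCC[C@H](O[Si](C)(C)C(C)(C)C)CCC[C@H](O)CCCCCC/C=C\C[C@@H]([C@@H](C)[C@H](O[Si](C)(C)C(C)(C)C)CCCCC[C@@H](C)O[Si](C)(C)C(C)(C)C)OC(=O)\C=C\1 | intermediate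
59 | CNP0392687.1 | CC1=C/C[C@H](O)C[C@@H](O)C[C@H](O)C[C@@H](O)C[C@H](O)C[C@@H](O)[C@@H](C)[C@H](O)/C(C)=C\C[C@H](O)CCC[C@H](O)CCC[C@H](O)CCCCCC/C=C\C[C@@H]([C@@H](C)[C@H](O)CCCCC[C@@H](C)O)OC(=O)\C=C\1 | target

**Totals**

Total step count: 41. Longest linear sequence: 25 steps (steps 1–14, 22–27, 37–41).

**Steps most likely to fail**

1. Step 40. What may go wrong: intermolecular chromium–aldehyde addition (oligomers) outrunning the 42-membered closure, or weak ligand control over the aldehyde face at C31. Fallback (known chemistry; the ring is closed at the lactone instead): it sets out from 36 and 53 and comes back at 59. 53 is silylated at O41 (Et3SiCl, imidazole) to the triethylsilyl ether F1, which iodine–zinc exchange (Et2Zn, CuI; then (Me3SiCH2)2Zn) turns into the mixed alkyl(trimethylsilylmethyl)zinc reagent F2. 36 is deprotected with DDQ to the C31 alcohol F3 and oxidised with Dess–Martin periodinane to the C31 aldehyde F4. F2 adds to F4 under Ti(Oi-Pr)4 and a catalytic amount of N,N'-bis(trifluoromethanesulfonyl)cyclohexane-1,2-diamine (catalytic asymmetric dialkylzinc addition, antipode chosen for the 31R carbinol) to give the coupled secondary alcohol F5, which TBSOTf converts into the C31 silyl ether F6. Stille coupling as in step 27 gives the dienoic acid F7; PPTS in MeOH removes only the triethylsilyl group to give the seco hydroxy acid F8; Yamaguchi macrolactonisation at high dilution gives the dodecakis-OTBS macrolide F9, and HF·pyridine as in step 41 gives 59.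

2. Step 26. What may go wrong: erosion of Z-selectivity and loss of material through diiodoalkene formation or β-elimination of the C7 silyloxy group in the iodo-olefination of a late, hindered aldehyde. Fallback: it sets out from 35 (with 53) and comes back at 55. Still–Gennari olefination of 35 (methyl 2-[bis(2,2,2-trifluoroethoxy)phosphoryl]propanoate, KHMDS, 18-crown-6, THF, −78 °C) gives the (Z)-2-methyl enoate F10; DIBAL-H gives the (Z)-allylic alcohol F11 and MnO2 the (Z)-enal F12. 53 is acylated with diethylphosphonoacetic acid (DCC, DMAP) to the phosphonoacetate F13. Horner–Wadsworth–Emmons coupling of F12 and F13 (LiCl, i-Pr2NEt, MeCN) forms the C2=C3 E-alkene and gives 55 directly, so that 36, 37 and step 37 are bypassed.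

3. Step 22. What may go wrong: insufficient facial discrimination in the alkenylchromium addition (partial anti-Felkin attack at C19), or epimerisation at C18 before addition. Fallback: it sets out from the C19 epimer mixture obtained in step 22 and comes back at 32. Oxidation with Dess–Martin periodinane gives the (Z)-enone F14, which is reduced under reagent control with 2-methyl-CBS-oxazaborolidine and catecholborane (antipode chosen for the 19S carbinol) to 32.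

**Further compounds**

F1 | step 40 | O41-triethylsilyl ether of 53 | ICCCCCC/C=C\C[C@H](O[Si](CC)(CC)CC)[C@@H](C)[C@H](O[Si](C)(C)C(C)(C)C)CCCCC[C@@H](C)O[Si](C)(C)C(C)(C)C
F2 | step 40 | mixed alkyl(trimethylsilylmethyl)zinc from F1 | C[Si](C)(C)C[Zn]CCCCCC/C=C\C[C@H](O[Si](CC)(CC)CC)[C@@H](C)[C@H](O[Si](C)(C)C(C)(C)C)CCCCC[C@@H](C)O[Si](C)(C)C(C)(C)C
F3 | step 40 | C4–C31 vinyl iodide with free 31-OH | C/C(I)=C/C[C@H](O[Si](C)(C)C(C)(C)C)C[C@@H](O[Si](C)(C)C(C)(C)C)C[C@H](O[Si](C)(C)C(C)(C)C)C[C@@H](O[Si](C)(C)C(C)(C)C)C[C@H](O[Si](C)(C)C(C)(C)C)C[C@@H](O[Si](C)(C)C(C)(C)C)[C@@H](C)[C@H](O[Si](C)(C)C(C)(C)C)/C(C)=C\C[C@H](O[Si](C)(C)C(C)(C)C)CCC[C@H](O[Si](C)(C)C(C)(C)C)CCCCO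
F4 | step 40 | C4–C31 vinyl iodide C31 aldehyde | C/C(I)=C/C[C@H](O[Si](C)(C)C(C)(C)C)C[C@@H](O[Si](C)(C)C(C)(C)C)C[C@H](O[Si](C)(C)C(C)(C)C)C[C@@H](O[Si](C)(C)C(C)(C)C)C[C@H](O[Si](C)(C)C(C)(C)C)C[C@@H](O[Si](C)(C)C(C)(C)C)[C@@H](C)[C@H](O[Si](C)(C)C(C)(C)C)/C(C)=C\C[C@H](O[Si](C)(C)C(C)(C)C)CCC[C@H](O[Si](C)(C)C(C)(C)C)CCCC=O
F5 | step 40 | C4–C50 coupled alcohol (31-OH, 41-OSiEt3) | C/C(I)=C/C[C@H](O[Si](C)(C)C(C)(C)C)C[C@@H](O[Si](C)(C)C(C)(C)C)C[C@H](O[Si](C)(C)C(C)(C)C)C[C@@H](O[Si](C)(C)C(C)(C)C)C[C@H](O[Si](C)(C)C(C)(C)C)C[C@@H](O[Si](C)(C)C(C)(C)C)[C@@H](C)[C@H](O[Si](C)(C)C(C)(C)C)/C(C)=C\C[C@H](O[Si](C)(C)C(C)(C)C)CCC[C@H](O[Si](C)(C)C(C)(C)C)CCC[C@H](O)CCCCCC/C=C\C[C@H](O[Si](CC)(CC)CC)[C@@H](C)[C@H](O[Si](C)(C)C(C)(C)C)CCCCC[C@@H](C)O[Si](C)(C)C(C)(C)C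
F6 | step 40 | C4–C50 vinyl iodide, 31-OTBS, 41-OSiEt3 | C/C(I)=C/C[C@H](O[Si](C)(C)C(C)(C)C)C[C@@H](O[Si](C)(C)C(C)(C)C)C[C@H](O[Si](C)(C)C(C)(C)C)C[C@@H](O[Si](C)(C)C(C)(C)C)C[C@H](O[Si](C)(C)C(C)(C)C)C[C@@H](O[Si](C)(C)C(C)(C)C)[C@@H](C)[C@H](O[Si](C)(C)C(C)(C)C)/C(C)=C\C[C@H](O[Si](C)(C)C(C)(C)C)CCC[C@H](O[Si](C)(C)C(C)(C)C)CCC[C@H](O[Si](C)(C)C(C)(C)C)CCCCCC/C=C\C[C@H](O[Si](CC)(CC)CC)[C@@H](C)[C@H](O[Si](C)(C)C(C)(C)C)CCCCC[C@@H](C)O[Si](C)(C)C(C)(C)C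
F7 | step 40 | C1–C50 dienoic acid, 41-OSiEt3 | OC(=O)/C=C/C(C)=C\C[C@H](O[Si](C)(C)C(C)(C)C)C[C@@H](O[Si](C)(C)C(C)(C)C)C[C@H](O[Si](C)(C)C(C)(C)C)C[C@@H](O[Si](C)(C)C(C)(C)C)C[C@H](O[Si](C)(C)C(C)(C)C)C[C@@H](O[Si](C)(C)C(C)(C)C)[C@@H](C)[C@H](O[Si](C)(C)C(C)(C)C)/C(C)=C\C[C@H](O[Si](C)(C)C(C)(C)C)CCC[C@H](O[Si](C)(C)C(C)(C)C)CCC[C@H](O[Si](C)(C)C(C)(C)C)CCCCCC/C=C\C[C@H](O[Si](CC)(CC)CC)[C@@H](C)[C@H](O[Si](C)(C)C(C)(C)C)CCCCC[C@@H](C)O[Si](C)(C)C(C)(C)C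
F8 | step 40 | seco hydroxy acid (free 41-OH) | OC(=O)/C=C/C(C)=C\C[C@H](O[Si](C)(C)C(C)(C)C)C[C@@H](O[Si](C)(C)C(C)(C)C)C[C@H](O[Si](C)(C)C(C)(C)C)C[C@@H](O[Si](C)(C)C(C)(C)C)C[C@H](O[Si](C)(C)C(C)(C)C)C[C@@H](O[Si](C)(C)C(C)(C)C)[C@@H](C)[C@H](O[Si](C)(C)C(C)(C)C)/C(C)=C\C[C@H](O[Si](C)(C)C(C)(C)C)CCC[C@H](O[Si](C)(C)C(C)(C)C)CCC[C@H](O[Si](C)(C)C(C)(C)C)CCCCCC/C=C\C[C@H](O)[C@@H](C)[C@H](O[Si](C)(C)C(C)(C)C)CCCCC[C@@H](C)O[Si](C)(C)C(C)(C)C
F9 | step 40 | dodecakis-OTBS macrolide | CC1=C/C[C@H](O[Si](C)(C)C(C)(C)C)C[C@@H](O[Si](C)(C)C(C)(C)C)C[C@H](O[Si](C)(C)C(C)(C)C)C[C@@H](O[Si](C)(C)C(C)(C)C)C[C@H](O[Si](C)(C)C(C)(C)C)C[C@@H](O[Si](C)(C)C(C)(C)C)[C@@H](C)[C@H](O[Si](C)(C)C(C)(C)C)/C(C)=C\C[C@H](O[Si](C)(C)C(C)(C)C)CCC[C@H](O[Si](C)(C)C(C)(C)C)CCC[C@H](O[Si](C)(C)C(C)(C)C)CCCCCC/C=C\C[C@@H]([C@@H](C)[C@H](O[Si](C)(C)C(C)(C)C)CCCCC[C@@H](C)O[Si](C)(C)C(C)(C)C)OC(=O)\C=C\1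
F10 | step 26 | C3–C31 (Z)-2-methyl enoate methyl ester | COC(=O)/C(C)=C\C[C@H](O[Si](C)(C)C(C)(C)C)C[C@@H](O[Si](C)(C)C(C)(C)C)C[C@H](O[Si](C)(C)C(C)(C)C)C[C@@H](O[Si](C)(C)C(C)(C)C)C[C@H](O[Si](C)(C)C(C)(C)C)C[C@@H](O[Si](C)(C)C(C)(C)C)[C@@H](C)[C@H](O[Si](C)(C)C(C)(C)C)/C(C)=C\C[C@H](O[Si](C)(C)C(C)(C)C)CCC[C@H](O[Si](C)(C)C(C)(C)C)CCCCOCc1ccc(OC)cc1
F11 | step 26 | C3–C31 (Z)-allylic alcohol | OC/C(C)=C\C[C@H](O[Si](C)(C)C(C)(C)C)C[C@@H](O[Si](C)(C)C(C)(C)C)C[C@H](O[Si](C)(C)C(C)(C)C)C[C@@H](O[Si](C)(C)C(C)(C)C)C[C@H](O[Si](C)(C)C(C)(C)C)C[C@@H](O[Si](C)(C)C(C)(C)C)[C@@H](C)[C@H](O[Si](C)(C)C(C)(C)C)/C(C)=C\C[C@H](O[Si](C)(C)C(C)(C)C)CCC[C@H](O[Si](C)(C)C(C)(C)C)CCCCOCc1ccc(OC)cc1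
F12 | step 26 | C3–C31 (Z)-enal | O=C/C(C)=C\C[C@H](O[Si](C)(C)C(C)(C)C)C[C@@H](O[Si](C)(C)C(C)(C)C)C[C@H](O[Si](C)(C)C(C)(C)C)C[C@@H](O[Si](C)(C)C(C)(C)C)C[C@H](O[Si](C)(C)C(C)(C)C)C[C@@H](O[Si](C)(C)C(C)(C)C)[C@@H](C)[C@H](O[Si](C)(C)C(C)(C)C)/C(C)=C\C[C@H](O[Si](C)(C)C(C)(C)C)CCC[C@H](O[Si](C)(C)C(C)(C)C)CCCCOCc1ccc(OC)cc1
F13 | step 26 | O41 diethylphosphonoacetate of 53 | ICCCCCC/C=C\C[C@H](OC(=O)CP(=O)(OCC)OCC)[C@@H](C)[C@H](O[Si](C)(C)C(C)(C)C)CCCCC[C@@H](C)O[Si](C)(C)C(C)(C)C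
F14 | step 22 | C5–C31 (Z)-enone (C19 ketone) | CC(C)(C)[Si](C)(C)OCC[C@H](O[Si](C)(C)C(C)(C)C)C[C@@H](O[Si](C)(C)C(C)(C)C)C[C@H](O[Si](C)(C)C(C)(C)C)C[C@@H](O[Si](C)(C)C(C)(C)C)C[C@H](O[Si](C)(C)C(C)(C)C)C[C@@H](O[Si](C)(C)C(C)(C)C)[C@@H](C)C(=O)/C(C)=C\C[C@H](O[Si](C)(C)C(C)(C)C)CCC[C@H](O[Si](C)(C)C(C)(C)C)CCCCOCc1ccc(OC)cc1
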